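**Assumption:** the facial sense of the new step 8 cannot be predicted with certainty. The (R)-Cp^x ligand is written; if the first run gives the 3S series (chiral HPLC, CD), its mirror image is used. Cp^x is a Cramer-type C2-symmetric binaphthyl-fused cyclopentadienyl with 3,3′-OMe groups. The target stereocentre (isoflavan C3) is R.

## Retrosynthetic overview

1. Target 19 ⇐ one-pot basic removal of the silyl ether and the carbamate from 17.
2. 17 ⇐ C3–C1′ bond: enantioselective Rh(III) ortho-C–H addition of chromenyl carbamate 16 across C3=C4 of 2H-chromene 8. This sets 3R and turns the pyran of 8 into the chroman.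
3. 8 ⇐ Au-catalysed ring closure of aryl propargyl ether 7 ⇐ dehydrogenative aromatisation of vinylogous ester 5 ⇐ cyclohexane-1,3-dione, prenyl bromide, propargyl alcohol.
4. 16 ⇐ 2,2-dimethylchromen-5-ol 15 ⇐ formal [3+3] pyran annulation of cyclohexane-1,3-dione with prenal, then aromatisation.
5. Ring order: A arene (step 3), then its pyran (step 4); dimethylpyran (step 5), then B arene (step 6); the two halves are joined in step 8.

## Route

**Step 1**
Reactants: 1 cyclohexane-1,3-dione; 2 1-bromo-3-methylbut-2-ene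
Product: 3 2-(3-methylbut-2-en-1-yl)cyclohexane-1,3-dione
Conditions: KOH (1.0 equiv), H2O, 0 °C → rt
Reagents that add atoms: none
Why: C-alkylation of the 1,3-dione enolate (SN2 at the primary allylic carbon) is favoured in water, where the enolate oxygens are hydrogen-bonded.

**Step 2**
Reactants: 3 2-(3-methylbut-2-en-1-yl)cyclohexane-1,3-dione; 4 prop-2-yn-1-ol
Product: 5 2-(3-methylbut-2-en-1-yl)-3-(prop-2-yn-1-yloxy)cyclohex-2-en-1-one
Conditions: PPh3, DIAD, THF, 0 °C → rt
Reagents that add atoms: none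
Why: Mitsunobu etherification of the acidic enol goes on oxygen because C-attack would build a quaternary centre, and the neutral conditions avoid acid-catalysed cyclisation of the enol onto the prenyl group.

**Step 3**
Reactants: 5 2-(3-methylbut-2-en-1-yl)-3-(prop-2-yn-1-yloxy)cyclohex-2-en-1-one
Product: 7 tert-butyldimethyl[2-(3-methylbut-2-en-1-yl)-3-(prop-2-yn-1-yloxy)phenoxy]silane, via TBS dienol ether 6 (not isolated)
Conditions: TBSOTf (1.1 equiv), Et3N (1.2 equiv), CH2Cl2, 0 °C; then DDQ (1.1 equiv), 0 °C → rt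
Reagents that add atoms: tert-butyldimethylsilyl trifluoromethanesulfonate, CC(C)(C)[Si](C)(C)OS(=O)(=O)C(F)(F)F
Why: soft enolisation gives a 1-silyloxy-3-alkoxycyclohexa-1,3-diene whichever proton is removed, and DDQ dehydrogenative aromatisation (hydride abstraction, proton loss) gives the aryl silyl ether without a strong base touching the terminal alkyne.

**Step 4**
Reactants: 7 tert-butyldimethyl[2-(3-methylbut-2-en-1-yl)-3-(prop-2-yn-1-yloxy)phenoxy]silane
Product: 8 tert-butyldimethyl{[8-(3-methylbut-2-en-1-yl)-2H-chromen-7-yl]oxy}silane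
Conditions: [JohnPhosAu(MeCN)]SbF6 (2 mol %), CH2Cl2, rt
Reagents that add atoms: none
Why: gold(I)-catalysed 6-endo-dig intramolecular hydroarylation of the aryl propargyl ether closes onto the only free ortho carbon, which is para to the silyloxy donor.

**Step 5**
Reactants: 1 cyclohexane-1,3-dione; 9 3-methylbut-2-enal
Product: 11 2,2-dimethyl-7,8-dihydro-2H-chromen-5(6H)-one, via oxatriene 10 (not isolated)
Conditions: ethylenediammonium diacetate (10 mol %), MeOH, rt → 50 °C
Reagents that add atoms: none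
Why: Knoevenagel condensation gives a 1-oxatriene that closes by oxa-6π electrocyclisation (formal [3+3] annulation).

**Step 6**
Reactants: 11 2,2-dimethyl-7,8-dihydro-2H-chromen-5(6H)-one
Product: 15 2,2-dimethyl-2H-chromen-5-ol, via α′-selenide 12 (not isolated), via selenoxide 13 (not isolated), via keto tautomer 14 (not isolated)
Conditions: LDA (1.1 equiv), THF, −78 °C; PhSeCl; then 30 % H2O2, pyridine, CH2Cl2, 0 °C → rt
Reagents that add atoms: none
Why: kinetic α′-enolate selenenylation and selenoxide syn-elimination give a cross-conjugated dienone that tautomerises to the phenol.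

**Step 7**
Reactants: 15 2,2-dimethyl-2H-chromen-5-ol
Product: 16 2,2-dimethyl-2H-chromen-5-yl diethylcarbamate
Conditions: ClC(O)NEt2, K2CO3, MeCN, reflux
Reagents that add atoms: diethylcarbamoyl chloride, CCN(CC)C(Cl)=O
Why: O-acylation of the phenoxide installs a carbamate that serves as both protecting group and ortho-directing group.

**Step 8**
Reactants: 8 tert-butyldimethyl{[8-(3-methylbut-2-en-1-yl)-2H-chromen-7-yl]oxy}silane; 16 2,2-dimethyl-2H-chromen-5-yl diethylcarbamate (1.3 equiv)
Product: 17 6-[(3R)-7-[(tert-butyldimethylsilyl)oxy]-8-(3-methylbut-2-en-1-yl)-3,4-dihydro-2H-chromen-3-yl]-2,2-dimethyl-2H-chromen-5-yl diethylcarbamate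
Conditions: [(R)-Cp^xRhI2]2 (2.5 mol %), AgSbF6 (10 mol %), CsOPiv (20 mol %), PivOH (1.0 equiv), DCE, 40 °C
Reagents that add atoms: none
Why: Proposed new method: enantioselective Cp^xRh(III)-catalysed, carbamate-directed ortho-C–H addition of an arene across a 2H-chromene (intermolecular hydroarylation). Pivalate-assisted C–H metalation at C6 of 16, its only ortho C–H, gives a six-membered rhodacycle; the aryl–Rh bond inserts the styrenic C3=C4 bond of 8 with aryl to C3 and Rh to the benzylic C4, the chiral Cp pocket choosing the alkene face and so setting C3 as R; the C4–Rh bond has no syn β-hydrogen (C3–H is anti, C4a has none), so PivOH protodemetalation closes the cycle instead of Heck elimination; the prenyl alkene and the gem-dimethyl-shielded chromene alkene of 16 are too hindered to insert, and the product has no ortho C–H left. Closest known reaction types: Cp*Rh(III) carbamate-directed oxidative ortho-olefination of phenol carbamates, and Rh(I)/chiral-diene hydroarylation of 2H-chromenes with arylboronic acids.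

**Step 9**
Reactants: 17 6-[(3R)-7-[(tert-butyldimethylsilyl)oxy]-8-(3-methylbut-2-en-1-yl)-3,4-dihydro-2H-chromen-3-yl]-2,2-dimethyl-2H-chromen-5-yl diethylcarbamate
Product: 19 6-[(3R)-7-hydroxy-8-(3-methylbut-2-en-1-yl)-3,4-dihydro-2H-chromen-3-yl]-2,2-dimethyl-2H-chromen-5-ol, via 7-hydroxy carbamate 18 (not isolated)
Conditions: KOH (20 equiv), EtOH/H2O 4:1, reflux, Ar; then aq. NH4Cl, 0 °C
Reagents that add atoms: none
Why: hydroxide cleaves the aryl silyl ether at silicon and then the carbamate by acyl substitution (basic hydrolysis), while the non-acidic C3–H leaves the R centre untouched.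

## Compound list

1 | cyclohexane-1,3-dione | O=C1CCCC(=O)C1 | starting material
2 | 1-bromo-3-methylbut-2-ene (prenyl bromide) | CC(C)=CCBr | starting material
3 | 2-(3-methylbut-2-en-1-yl)cyclohexane-1,3-dione | CC(C)=CCC1C(=O)CCCC1=O | intermediate
4 | prop-2-yn-1-ol | C#CCO | starting material
5 | 2-(3-methylbut-2-en-1-yl)-3-(prop-2-yn-1-yloxy)cyclohex-2-en-1-one | CC(C)=CCC1=C(OCC#C)CCCC1=O | intermediate
6 | tert-butyldimethyl{[6-(3-methylbut-2-en-1-yl)-5-(prop-2-yn-1-yloxy)cyclohexa-1,5-dien-1-yl]oxy}silane (drawn as the α′-deprotonated isomer; the γ-isomer gives the same 7) | CC(C)=CCC1=C(OCC#C)CCC=C1O[Si](C)(C)C(C)(C)C | intermediate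
7 | tert-butyldimethyl[2-(3-methylbut-2-en-1-yl)-3-(prop-2-yn-1-yloxy)phenoxy]silane | CC(C)=CCc1c(OCC#C)cccc1O[Si](C)(C)C(C)(C)C | intermediate
8 | tert-butyldimethyl{[8-(3-methylbut-2-en-1-yl)-2H-chromen-7-yl]oxy}silane | CC(C)=CCc1c(O[Si](C)(C)C(C)(C)C)ccc2c1OCC=C2 | intermediate
9 | 3-methylbut-2-enal | CC(C)=CC=O | starting material
10 | 2-(3-methylbut-2-en-1-ylidene)cyclohexane-1,3-dione | CC(C)=CC=C1C(=O)CCCC1=O | intermediate
11 | 2,2-dimethyl-7,8-dihydro-2H-chromen-5(6H)-one | CC1(C)C=CC2=C(O1)CCCC2=O | intermediate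
12 | 2,2-dimethyl-6-(phenylselanyl)-7,8-dihydro-2H-chromen-5(6H)-one (racemic) | CC1(C)C=CC2=C(O1)CCC([Se]c1ccccc1)C2=O | intermediate
13 | 2,2-dimethyl-6-(phenylseleninyl)-7,8-dihydro-2H-chromen-5(6H)-one (selenoxide, diastereomer mixture) | CC1(C)C=CC2=C(O1)CCC([Se](=O)c1ccccc1)C2=O | intermediate
14 | 2,2-dimethyl-2H-chromen-5(8H)-one | CC1(C)C=CC2=C(O1)CC=CC2=O | intermediate
15 | 2,2-dimethyl-2H-chromen-5-ol | CC1(C)C=Cc2c(O)cccc2O1 | intermediate
16 | 2,2-dimethyl-2H-chromen-5-yl diethylcarbamate | CCN(CC)C(=O)Oc1cccc2c1C=CC(C)(C)O2 | intermediate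
17 | 6-[(3R)-7-[(tert-butyldimethylsilyl)oxy]-8-(3-methylbut-2-en-1-yl)-3,4-dihydro-2H-chromen-3-yl]-2,2-dimethyl-2H-chromen-5-yl diethylcarbamate | CC(C)=CCc1c(O[Si](C)(C)C(C)(C)C)ccc2c1OC[C@@H](c1ccc3c(c1OC(=O)N(CC)CC)C=CC(C)(C)O3)C2 | intermediate
18 | 6-[(3R)-7-hydroxy-8-(3-methylbut-2-en-1-yl)-3,4-dihydro-2H-chromen-3-yl]-2,2-dimethyl-2H-chromen-5-yl diethylcarbamate | CC(C)=CCc1c(O)ccc2c1OC[C@@H](c1ccc3c(c1OC(=O)N(CC)CC)C=CC(C)(C)O3)C2 | intermediate
19 | 6-[(3R)-7-hydroxy-8-(3-methylbut-2-en-1-yl)-3,4-dihydro-2H-chromen-3-yl]-2,2-dimethyl-2H-chromen-5-ol | CC(C)=CCc1c(O)ccc2c1OC[C@@H](c1ccc3c(c1O)C=CC(C)(C)O3)C2 | target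

## Step count

Total step count: 9 (steps 1–4 for 8, steps 5–7 for 16, then steps 8 and 9).
Longest linear sequence: 6 (steps 1, 2, 3, 4, 8, 9), which is two thirds of the total.

## Three steps most likely to fail

**Step 8 (new reaction).** The weakly coordinating carbamate may metalate slowly, the internal styrenic alkene may insert sluggishly or with the wrong regiochemistry, and the enantioselectivity is untested. The fallback uses known chemistry, sets out from 16 and comes back at 17. Directed ortho-metalation of 16 (s-BuLi, TMEDA, THF, −78 °C; B(OMe)3; aq. NH4Cl) gives [5-(diethylcarbamoyloxy)-2,2-dimethyl-2H-chromen-6-yl]boronic acid F1. F1 is then added across 8 by the rhodium(I)/chiral-diene asymmetric hydroarylation of 2H-chromenes with arylboronic acids ([Rh(OH)(diene*)]2, dioxane/H2O, 60 °C, no added base), giving 17.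

**Step 3.** DDQ may desilylate the intermediate or attack the benzylic-allylic prenyl CH2. The fallback sets out from 3 and comes back at 7; it introduces the alkyne only after aromatisation so that enolate chemistry can be used. TBSCl and imidazole in DMF convert 3 into 3-[(tert-butyldimethylsilyl)oxy]-2-(3-methylbut-2-en-1-yl)cyclohex-2-en-1-one F2. LDA and then PhSeCl at −78 °C give 3-[(tert-butyldimethylsilyl)oxy]-2-(3-methylbut-2-en-1-yl)-6-(phenylselanyl)cyclohex-2-en-1-one F3. mCPBA at −78 °C oxidises it to 3-[(tert-butyldimethylsilyl)oxy]-2-(3-methylbut-2-en-1-yl)-6-(phenylseleninyl)cyclohex-2-en-1-one F4. On warming, F4 eliminates to 3-[(tert-butyldimethylsilyl)oxy]-2-(3-methylbut-2-en-1-yl)cyclohexa-2,5-dien-1-one F5, which tautomerises to 3-[(tert-butyldimethylsilyl)oxy]-2-(3-methylbut-2-en-1-yl)phenol F6. Propargyl bromide and K2CO3 in acetone then give 7.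

**Step 9.** The carbamate sits between two ortho substituents and may hydrolyse slowly, while the electron-rich phenoxides are air-sensitive at reflux. The fallback sets out from 17 and comes back at 19; it replaces hydrolysis by stepwise reductive and fluoride cleavage. LiAlH4 in THF (0 °C → reflux) removes the carbamate to give 6-[(3R)-7-[(tert-butyldimethylsilyl)oxy]-8-(3-methylbut-2-en-1-yl)-3,4-dihydro-2H-chromen-3-yl]-2,2-dimethyl-2H-chromen-5-ol F7. TBAF in THF at 0 °C then gives 19.

## Further compounds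

F1 | step 8 | [5-(diethylcarbamoyloxy)-2,2-dimethyl-2H-chromen-6-yl]boronic acid | CCN(CC)C(=O)Oc1c(B(O)O)ccc2c1C=CC(C)(C)O2
F2 | step 3 | 3-[(tert-butyldimethylsilyl)oxy]-2-(3-methylbut-2-en-1-yl)cyclohex-2-en-1-one | CC(C)=CCC1=C(O[Si](C)(C)C(C)(C)C)CCCC1=O
F3 | step 3 | 3-[(tert-butyldimethylsilyl)oxy]-2-(3-methylbut-2-en-1-yl)-6-(phenylselanyl)cyclohex-2-en-1-one | CC(C)=CCC1=C(O[Si](C)(C)C(C)(C)C)CCC([Se]c2ccccc2)C1=O
F4 | step 3 | 3-[(tert-butyldimethylsilyl)oxy]-2-(3-methylbut-2-en-1-yl)-6-(phenylseleninyl)cyclohex-2-en-1-one | CC(C)=CCC1=C(O[Si](C)(C)C(C)(C)C)CCC([Se](=O)c2ccccc2)C1=O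
F5 | step 3 | 3-[(tert-butyldimethylsilyl)oxy]-2-(3-methylbut-2-en-1-yl)cyclohexa-2,5-dien-1-one | CC(C)=CCC1=C(O[Si](C)(C)C(C)(C)C)CC=CC1=O
F6 | step 3 | 3-[(tert-butyldimethylsilyl)oxy]-2-(3-methylbut-2-en-1-yl)phenol | CC(C)=CCc1c(O)cccc1O[Si](C)(C)C(C)(C)C
F7 | step 9 | 6-[(3R)-7-[(tert-butyldimethylsilyl)oxy]-8-(3-methylbut-2-en-1-yl)-3,4-dihydro-2H-chromen-3-yl]-2,2-dimethyl-2H-chromen-5-ol | CC(C)=CCc1c(O[Si](C)(C)C(C)(C)C)ccc2c1OC[C@@H](c1ccc3c(c1O)C=CC(C)(C)O3)C2
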